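Ring B of this ent-labdane contains one unsubstituted methylene, C7, lying between C6 and C8, and C8 is the carbon that must finally carry C17 and the C7=C8 double bond. Ring B is therefore traced back to a cyclopentanone built from C5, C6, C8, C9 and C10, into which C7 is inserted. In one operation trimethylsilyldiazomethane forms C6–C7 and C7–C8, enlarges the five-membered ring to ring B and leaves the ketone at C8, ready for enol triflate carbonylation. The substrate is an enantiopure trans-fused 4,4,7a-trimethylhydrindan-2-one whose C9 bears the ketal-masked 3-oxobutyl chain, with C5, C9 and C10 already set.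

Key step: step 9

Remark: labdane numbering is used for the bicyclic compounds throughout, and the acyl group is read as 30-hydroxytriacontanoyl (carbonyl carbon plus 29 methylenes).

Step 1
Reactants: 1 2,2,6-trimethylcyclohexan-1-one (racemic); 2 allyl chloroformate
Product: 4 allyl 2,6,6-trimethylcyclohex-1-en-1-yl carbonate, via lithium enolate 3 (not isolated)
Conditions: LiN(SiMe3)2, THF, 0 °C; then 2, −78 → 25 °C
Reagents that add atoms: none
Why: Enolate O-acylation: the only enolate that 1 can form is the tetrasubstituted one, which the hard chloroformate acylates on oxygen, and the racemic C–H centre of 1 is erased on enolisation.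

Step 2
Reactants: 4 allyl 2,6,6-trimethylcyclohex-1-en-1-yl carbonate
Product: 5 (S)-2-allyl-2,6,6-trimethylcyclohexan-1-one
Conditions: Pd2(dba)3 (2.5 mol %), (S)-t-Bu-PHOX (6 mol %), THF, 25 °C
Reagents that add atoms: none
Why: Palladium-catalysed decarboxylative asymmetric allylic alkylation (Tsuji allylation): loss of CO2 gives an allylpalladium enolate that recombines inside the pocket of (S)-t-Bu-PHOX, the ligand enantiomer that gives (S)-configured α-quaternary cyclohexanones, so the future C10 is set here as (S).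

Step 3
Reactants: 5 (S)-2-allyl-2,6,6-trimethylcyclohexan-1-one
Product: 6 (S)-2,2,6-trimethyl-6-(2-oxopropyl)cyclohexan-1-one
Conditions: PdCl2 (10 mol %), Cu(OAc)2·H2O (25 mol %), O2 (1 atm), DMA/H2O (7:1), 25 °C
Reagents that add atoms: water, O
Why: Tsuji–Wacker oxidation converts the terminal alkene into the methyl ketone with Markovnikov selectivity and does not touch the hindered ring ketone or the quaternary centre.

Step 4
Reactants: 6 (S)-2,2,6-trimethyl-6-(2-oxopropyl)cyclohexan-1-one
Product: 7 (7aS)-4,4,7a-trimethyl-1,4,5,6,7,7a-hexahydro-2H-inden-2-one (bicyclic enone with C5=C6 and the C8 ketone)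
Conditions: KOH (cat), xylenes, 110 °C, Dean–Stark trap
Reagents that add atoms: none
Why: Intramolecular aldol condensation: the ring ketone has no α-hydrogen, so only the methyl group of the side-chain ketone can add to it, and dehydration gives the cyclopentenone with C5=C6.

Step 5
Reactants: 8 ethyl (2-methyl-1,3-dioxolan-2-yl)acetate
Product: 9 (2-methyl-1,3-dioxolan-2-yl)acetaldehyde
Conditions: i-Bu2AlH (1.05 equiv), CH2Cl2, −78 °C
Reagents that add atoms: none
Why: Partial ester reduction: at −78 °C the tetrahedral aluminium hemiacetal is stable and releases the aldehyde only on work-up, the ketal being inert to the hydride.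

Step 6
Reactants: 7 (7aS)-4,4,7a-trimethyl-1,4,5,6,7,7a-hexahydro-2H-inden-2-one; 9 (2-methyl-1,3-dioxolan-2-yl)acetaldehyde
Product: 11 (7aS)-1-[1-hydroxy-2-(2-methyl-1,3-dioxolan-2-yl)ethyl]-4,4,7a-trimethyl-1,4,5,6,7,7a-hexahydro-2H-inden-2-one (diastereomer mixture at C9 and C11), via lithium dienolate 10 (not isolated)
Conditions: LiN(i-Pr)2, THF, −78 °C; then 9, −78 °C; AcOH quench at −78 °C
Reagents that add atoms: none
Why: Directed aldol addition: 7 has no γ-hydrogen because C4 and C10 are quaternary, so the base can only form the cross-conjugated C9 enolate 10, which adds to the aldehyde faster than it deprotonates it at −78 °C; the two uncontrolled centres are removed in steps 7 and 8.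

Step 7
Reactants: 11 aldol adduct
Product: 13 (7aR)-4,4,7a-trimethyl-1-[2-(2-methyl-1,3-dioxolan-2-yl)ethylidene]-1,4,5,6,7,7a-hexahydro-2H-inden-2-one (C9=C11 geometry not controlled), via mesylate 12 (not isolated)
Conditions: MsCl, Et3N, CH2Cl2, 0 °C; then DBU, 25 °C
Reagents that add atoms: none
Why: Aldol dehydration by mesylation and E1cB elimination through the C9 enolate puts the new double bond in conjugation with the C8 ketone, and its geometry is irrelevant because it is hydrogenated next.

Step 8
Reactants: 13 cross-conjugated dienone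
Product: 14 (1S,3aR,7aR)-4,4,7a-trimethyl-1-[2-(2-methyl-1,3-dioxolan-2-yl)ethyl]octahydro-2H-inden-2-one (trans-fused; H5 anti and the C9 chain syn to the C10 methyl)
Conditions: H2 (3 atm), 10% Pd/C, EtOAc, 25 °C
Reagents that add atoms: none
Why: Heterogeneous catalytic hydrogenation saturates C9=C11 and C5=C6 from the face opposite the two syn-axial methyls (C20 on C10 and the axial methyl on C4), so H9 and H5 both enter anti to C20, which sets C9 (S, chain cis to C20) and C5 (R, trans fusion) in one operation, whereas enolate alkylation at C9 would have put the chain trans to C20.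

Step 9
Reactants: 14 (1S,3aR,7aR)-4,4,7a-trimethyl-1-[2-(2-methyl-1,3-dioxolan-2-yl)ethyl]octahydro-2H-inden-2-one; 15 trimethylsilyldiazomethane
Product: 17 ent-14,15,17-trinorlabdane-8,13-dione 13-ethylene ketal ((5R,9S,10R)-13,13-ethylenedioxy-14,15,17-trinorlabdan-8-one), via 7-silyl ketone 16 (not isolated)
Conditions: 15 (1.5 equiv), AlMe3 (2 equiv), CH2Cl2, −78 → −20 °C; aqueous work-up; then Bu4NF, AcOH, THF, 0 °C
Reagents that add atoms: none
Why: AlMe3 activates the C8 carbonyl, the diazo carbon of 15 adds to it, and loss of N2 from the diazonium aluminate is coupled to a 1,2-shift of the C6 methylene, which forms C7–C8 and C6–C7 and turns the cyclopentanone into the cyclohexanone of ring B (Lewis-acid-promoted diazoalkane homologation of a cyclic ketone, Tiffeneau–Demjanov type). Ring B is closed by ring expansion, not by cyclisation, so the trans fusion is inherited unchanged. No stereocentre is created: C5, C9 and C10 come from steps 2 and 8, and the transient C7 silyl centre of 16 is erased when fluoride removes the silicon. The step needs migration of C6 and not C9 and a single insertion; C9 is tertiary and next to quaternary C10, so the bulky silyldiazomethyl unit aligns for migration of the CH2 side, and the α-silyl ketone 16 is too hindered to react again. AlMe3 at low temperature should leave the dioxolane intact, and the AcOH-buffered desilylation avoids enolisation toward C9, so the equatorial chain set in step 8 is kept.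

Step 10
Reactants: 17 ent-14,15,17-trinorlabdane-8,13-dione 13-ethylene ketal
Product: 19 (5R,9S,10R)-13,13-ethylenedioxy-14,15,17-trinorlabd-7-en-8-yl trifluoromethanesulfonate, via lithium enolate 18 (not isolated)
Conditions: LiN(i-Pr)2, THF, −78 °C; then N-(5-chloropyridin-2-yl)bis(trifluoromethanesulfonimide), −78 → 0 °C
Reagents that add atoms: N-(5-chloropyridin-2-yl)bis(trifluoromethanesulfonimide), FC(F)(F)S(=O)(=O)N(c1ccc(Cl)cn1)S(=O)(=O)C(F)(F)F
Why: Regioselective enol triflate formation: kinetic deprotonation occurs at the C7 methylene and not at the hindered tertiary C9–H, and O-sulfonylation of enolate 18 fixes the C7=C8 position without touching C9.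

Step 11
Reactants: 19 enol triflate
Product: 20 methyl (5R,9S,10R)-13,13-ethylenedioxy-14,15-dinorlabd-7-en-17-oate
Conditions: Pd(OAc)2 (5 mol %), PPh3 (10 mol %), CO (1 atm), MeOH, Et3N, DMF, 50 °C
Reagents that add atoms: carbon monoxide, [C-]#[O+]; methanol, CO
Why: Palladium-catalysed alkoxycarbonylation of an enol triflate: oxidative addition to zerovalent palladium formed in situ, CO insertion and methanolysis of the acylpalladium install C17 on C8 with the C7=C8 bond fixed.

Step 12
Reactants: 20 unsaturated methyl ester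
Product: 21 (5R,9S,10R)-13,13-ethylenedioxy-14,15-dinorlabd-7-en-17-ol
Conditions: i-Bu2AlH (2.5 equiv), CH2Cl2, −78 → 0 °C
Reagents that add atoms: none
Why: Ester reduction: i-Bu2AlH reduces the conjugated ester in the 1,2 sense to the primary allylic alcohol and leaves the ketal and the trisubstituted alkene alone.

Step 13
Reactants: 21 allylic alcohol
Product: 22 (5R,9S,10R)-17-(tert-butyldiphenylsilyloxy)-13,13-ethylenedioxy-14,15-dinorlabd-7-ene
Conditions: t-BuPh2SiCl, imidazole, DMF, 25 °C
Reagents that add atoms: tert-butyl(chloro)diphenylsilane, CC(C)(C)[Si](Cl)(c1ccccc1)c1ccccc1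
Why: Silyl ether protection of the primary allylic O17 differentiates it from O15, which is generated later and must be the only free hydroxyl when the acyl group is attached, and this silyl group survives the acid of step 14.

Step 14
Reactants: 22 silyl ether ketal
Product: 23 (5R,9S,10R)-17-(tert-butyldiphenylsilyloxy)-14,15-dinorlabd-7-en-13-one
Conditions: PPTS (cat), acetone/H2O (10:1), 55 °C
Reagents that add atoms: water, O
Why: Ketal deprotection by mild acid-catalysed hydrolysis frees the C13 methyl ketone without cleaving the robust silyl ether or moving the C7=C8 bond.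

Step 15
Reactants: 23 methyl ketone
Product: 24 ethyl (5R,9S,10R,13E)-17-(tert-butyldiphenylsilyloxy)labda-7,13-dien-15-oate
Conditions: (EtO)2P(O)CH2CO2Et, NaH, THF, 0 → 50 °C; minor 13Z isomer removed by chromatography
Reagents that add atoms: triethyl phosphonoacetate, CCOC(=O)CP(=O)(OCC)OCC
Why: Horner–Wadsworth–Emmons olefination of the methyl ketone, with reversible addition of the phosphonate anion, favours the (E)-enoate in which the ester is trans to the larger C12 chain.

Step 16
Reactants: 24 (E)-enoate
Product: 25 (5R,9S,10R,13E)-17-(tert-butyldiphenylsilyloxy)labda-7,13-dien-15-ol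
Conditions: i-Bu2AlH (2.5 equiv), CH2Cl2, −78 °C
Reagents that add atoms: none
Why: Ester reduction: 1,2-reduction of the enoate gives the primary allylic alcohol with the C13=C14 geometry unchanged.

Step 17
Reactants: 26 15-bromopentadecanoic acid
Product: 27 15-bromopentadecan-1-ol
Conditions: BH3·THF, THF, 0 → 25 °C
Reagents that add atoms: none
Why: Chemoselective carboxylic acid reduction: borane reduces the acid through its acyloxyborane and leaves the primary bromide untouched.

Step 18
Reactants: 27 15-bromopentadecan-1-ol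
Product: 28 (15-bromopentadecyloxy)(tert-butyl)diphenylsilane
Conditions: t-BuPh2SiCl, imidazole, CH2Cl2, 25 °C
Reagents that add atoms: tert-butyl(chloro)diphenylsilane, CC(C)(C)[Si](Cl)(c1ccccc1)c1ccccc1
Why: Silyl ether protection of the primary alcohol, chosen so that both hydroxyl protecting groups of the final ester fall in one fluoride step and so that the bromide can be turned into a Grignard reagent.

Step 19
Reactants: 28 (15-bromopentadecyloxy)(tert-butyl)diphenylsilane; 26 15-bromopentadecanoic acid
Product: 31 30-(tert-butyldiphenylsilyloxy)triacontanoic acid, via Grignard reagent 29 (not isolated), via chloromagnesium carboxylate 30 (not isolated)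
Conditions: 28, Mg, THF, 50 °C; separately 26, MeMgCl (1.0 equiv), THF, −20 °C; then Li2CuCl4 (3 mol %) and the solution of 29, −20 → 0 °C; 1 M HCl work-up
Reagents that add atoms: none
Why: Copper-catalysed sp3–sp3 cross-coupling of a Grignard reagent with a primary alkyl bromide (Kochi coupling): the carboxyl group is masked in the flask as its unreactive chloromagnesium salt 30, so the organocopper species formed from 29 displaces only the bromide and joins the two C15 halves into the C30 chain.

Step 20
Reactants: 25 (5R,9S,10R,13E)-17-(tert-butyldiphenylsilyloxy)labda-7,13-dien-15-ol; 31 30-(tert-butyldiphenylsilyloxy)triacontanoic acid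
Product: 32 (5R,9S,10R,13E)-17-(tert-butyldiphenylsilyloxy)labda-7,13-dien-15-yl 30-(tert-butyldiphenylsilyloxy)triacontanoate
Conditions: EDC·HCl, DMAP (cat), CH2Cl2, 25 °C
Reagents that add atoms: none
Why: Carbodiimide esterification (Steglich) acylates the only free hydroxyl, the unhindered primary allylic O15, under neutral conditions that avoid allylic transposition.

Step 21
Reactants: 32 bis-silylated ester
Product: 33 ent-labda-7,13E-diene-15,17-diol 15-(30-hydroxytriacontanoate) ((5R,9S,10R,13E)-17-hydroxylabda-7,13-dien-15-yl 30-hydroxytriacontanoate), the target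
Conditions: Bu4NF, AcOH, THF, 25 → 40 °C
Reagents that add atoms: none
Why: Fluoride-mediated silyl ether cleavage removes both silyl groups at once, and the AcOH buffer keeps the allylic ester from being hydrolysed or transposed.

Compound list
1 | 2,2,6-trimethylcyclohexan-1-one (racemic) | CC1CCCC(C)(C)C1=O | starting material
2 | allyl chloroformate | C=CCOC(Cl)=O | starting material
3 | lithium 2,6,6-trimethylcyclohex-1-en-1-olate | [Li+].[O-]C1=C(C)CCCC1(C)C | intermediate
4 | allyl 2,6,6-trimethylcyclohex-1-en-1-yl carbonate | C=CCOC(=O)OC1=C(C)CCCC1(C)C | intermediate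
5 | (S)-2-allyl-2,6,6-trimethylcyclohexan-1-one | C=CC[C@]1(C)CCCC(C)(C)C1=O | intermediate
6 | (S)-2,2,6-trimethyl-6-(2-oxopropyl)cyclohexan-1-one | CC(=O)C[C@]1(C)CCCC(C)(C)C1=O | intermediate
7 | (7aS)-4,4,7a-trimethyl-1,4,5,6,7,7a-hexahydro-2H-inden-2-one | O=C1C[C@]2(C)CCCC(C)(C)C2=C1 | intermediate
8 | ethyl (2-methyl-1,3-dioxolan-2-yl)acetate | CCOC(=O)CC1(C)OCCO1 | starting material
9 | (2-methyl-1,3-dioxolan-2-yl)acetaldehyde | O=CCC1(C)OCCO1 | intermediate
10 | lithium dienolate of 7 (O–C8=C9, C5=C6 retained, 7aS) | [Li+].[O-]C1=C[C@]2(C)CCCC(C)(C)C2=C1 | intermediate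
11 | (7aS)-1-[1-hydroxy-2-(2-methyl-1,3-dioxolan-2-yl)ethyl]-4,4,7a-trimethyl-1,4,5,6,7,7a-hexahydro-2H-inden-2-one (C9 and C11 not controlled) | CC1(OCCO1)CC(O)C2C(=O)C=C3C(C)(C)CCC[C@@]23C | intermediate
12 | methanesulfonate of 11 (C9 and C11 not controlled) | CC1(OCCO1)CC(OS(C)(=O)=O)C2C(=O)C=C3C(C)(C)CCC[C@@]23C | intermediate
13 | (7aR)-4,4,7a-trimethyl-1-[2-(2-methyl-1,3-dioxolan-2-yl)ethylidene]-1,4,5,6,7,7a-hexahydro-2H-inden-2-one (C9=C11 geometry not controlled; quaternary centre unchanged, only its CIP label changes) | CC1(OCCO1)CC=C2C(=O)C=C3C(C)(C)CCC[C@@]23C | intermediate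
14 | (1S,3aR,7aR)-4,4,7a-trimethyl-1-[2-(2-methyl-1,3-dioxolan-2-yl)ethyl]octahydro-2H-inden-2-one (trans-fused, chain cis to the 7a-methyl) | CC1(OCCO1)CC[C@@H]2C(=O)C[C@@H]3C(C)(C)CCC[C@@]23C | intermediate
15 | trimethylsilyldiazomethane | C[Si](C)(C)C=[N+]=[N-] | starting material
16 | (5R,9S,10R)-13,13-ethylenedioxy-7-(trimethylsilyl)-14,15,17-trinorlabdan-8-one (C7 not controlled) | CC1(OCCO1)CC[C@@H]2C(=O)C([Si](C)(C)C)C[C@@H]3C(C)(C)CCC[C@@]23C | intermediate
17 | ent-14,15,17-trinorlabdane-8,13-dione 13-ethylene ketal, (5R,9S,10R) | CC1(OCCO1)CC[C@@H]2C(=O)CC[C@@H]3C(C)(C)CCC[C@@]23C | intermediate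
18 | lithium C7=C8 enolate of 17 | [Li+].CC1(OCCO1)CC[C@@H]2C([O-])=CC[C@@H]3C(C)(C)CCC[C@@]23C | intermediate
19 | (5R,9S,10R)-13,13-ethylenedioxy-14,15,17-trinorlabd-7-en-8-yl trifluoromethanesulfonate | CC1(OCCO1)CC[C@@H]2C(OS(=O)(=O)C(F)(F)F)=CC[C@@H]3C(C)(C)CCC[C@@]23C | intermediate
20 | methyl (5R,9S,10R)-13,13-ethylenedioxy-14,15-dinorlabd-7-en-17-oate | CC1(OCCO1)CC[C@@H]2C(C(=O)OC)=CC[C@@H]3C(C)(C)CCC[C@@]23C | intermediate
21 | (5R,9S,10R)-13,13-ethylenedioxy-14,15-dinorlabd-7-en-17-ol | CC1(OCCO1)CC[C@@H]2C(CO)=CC[C@@H]3C(C)(C)CCC[C@@]23C | intermediate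
22 | (5R,9S,10R)-17-(tert-butyldiphenylsilyloxy)-13,13-ethylenedioxy-14,15-dinorlabd-7-ene | CC1(OCCO1)CC[C@@H]2C(CO[Si](c4ccccc4)(c5ccccc5)C(C)(C)C)=CC[C@@H]3C(C)(C)CCC[C@@]23C | intermediate
23 | (5R,9S,10R)-17-(tert-butyldiphenylsilyloxy)-14,15-dinorlabd-7-en-13-one | CC(=O)CC[C@@H]1C(CO[Si](c2ccccc2)(c3ccccc3)C(C)(C)C)=CC[C@@H]4C(C)(C)CCC[C@@]14C | intermediate
24 | ethyl (5R,9S,10R,13E)-17-(tert-butyldiphenylsilyloxy)labda-7,13-dien-15-oate | CCOC(=O)/C=C(\C)CC[C@@H]1C(CO[Si](c2ccccc2)(c3ccccc3)C(C)(C)C)=CC[C@@H]4C(C)(C)CCC[C@@]14C | intermediate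
25 | (5R,9S,10R,13E)-17-(tert-butyldiphenylsilyloxy)labda-7,13-dien-15-ol | C/C(=C\CO)CC[C@@H]1C(CO[Si](c2ccccc2)(c3ccccc3)C(C)(C)C)=CC[C@@H]4C(C)(C)CCC[C@@]14C | intermediate
26 | 15-bromopentadecanoic acid | OC(=O)CCCCCCCCCCCCCCBr | starting material
27 | 15-bromopentadecan-1-ol | OCCCCCCCCCCCCCCCBr | intermediate
28 | (15-bromopentadecyloxy)(tert-butyl)diphenylsilane | BrCCCCCCCCCCCCCCCO[Si](c1ccccc1)(c2ccccc2)C(C)(C)C | intermediate
29 | [15-(tert-butyldiphenylsilyloxy)pentadecyl]magnesium bromide | Br[Mg]CCCCCCCCCCCCCCCO[Si](c1ccccc1)(c2ccccc2)C(C)(C)C | intermediate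
30 | chloromagnesium 15-bromopentadecanoate | [Mg+2].[Cl-].[O-]C(=O)CCCCCCCCCCCCCCBr | intermediate
31 | 30-(tert-butyldiphenylsilyloxy)triacontanoic acid | OC(=O)CCCCCCCCCCCCCCCCCCCCCCCCCCCCCO[Si](c1ccccc1)(c2ccccc2)C(C)(C)C | intermediate
32 | (5R,9S,10R,13E)-17-(tert-butyldiphenylsilyloxy)labda-7,13-dien-15-yl 30-(tert-butyldiphenylsilyloxy)triacontanoate | C/C(=C\COC(=O)CCCCCCCCCCCCCCCCCCCCCCCCCCCCCO[Si](c5ccccc5)(c6ccccc6)C(C)(C)C)CC[C@@H]1C(CO[Si](c2ccccc2)(c3ccccc3)C(C)(C)C)=CC[C@@H]4C(C)(C)CCC[C@@]14C | intermediate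
33 | ent-labda-7,13E-diene-15,17-diol 15-(30-hydroxytriacontanoate), (5R,9S,10R,13E) | C/C(=C\COC(=O)CCCCCCCCCCCCCCCCCCCCCCCCCCCCCO)CC[C@@H]1C(CO)=CC[C@@H]2C(C)(C)CCC[C@@]12C | target

Total step count: 21. Longest linear sequence: 17 steps (steps 1–4, 6–16, 20 and 21); steps 5 and 17–19 are side branches.

Steps most likely to fail

Step 9. The wrong α-carbon (C9) may migrate, a second insertion may follow on the product ketone, or the Lewis acid may open the dioxolane. The fallback sets out from 14 and replaces the insertion by a regiospecific cyclopropanation and oxidative ring opening. Kinetic deprotonation at the C6 methylene (LiN(i-Pr)2, Me3SiCl, THF, −78 °C) would give the C6=C8 trimethylsilyl enol ether F1. Cyclopropanation with Et2Zn and CH2I2 in CH2Cl2 at 0 °C would give the siloxycyclopropane F2, in which the new methylene bridges C6 and C8. FeCl3 in DMF with pyridine at 0 °C (Ito–Saegusa ring expansion) would cleave the internal C6–C8 bond to the 6-chloro-8-ketone F3, and NaOAc in MeOH would eliminate HCl to the 6-en-8-one F4. Hydrogenation of C6=C7 (H2, Pd/C, EtOAc) would return the route to 17.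

Step 8. Hydrogen delivery to the hindered C5=C6 bond may be slow or may occur from the methyl-bearing face, which would leave a mono-enone or erode the trans fusion. The fallback sets out from 13. Hydrogenation at 1 atm over Pd/C would be stopped after one equivalent, to give the C5=C6 enone with the C9 chain already cis to C20, F5. Homogeneous conjugate reduction with the bulky copper hydride [(Ph3P)CuH]6 in benzene with a little water, followed by NH4Cl, would then deliver hydride to C5 from the face opposite both axial methyls and return the route to 14.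

Step 15. The olefination of the unbiased methyl ketone may show only modest E/Z selectivity, with loss of material on separating the isomers. The fallback sets out from 23 and builds the trisubstituted alkene by syn-carbometalation. Kinetic enolisation on the methyl side and trapping (LiN(i-Pr)2, THF, −78 °C; ClP(O)(OEt)2) would give the enol phosphate F6, and excess LiN(i-Pr)2 (−78 → 25 °C) would eliminate it to the terminal alkyne F7. Zirconium-catalysed carboalumination (AlMe3, Cp2ZrCl2 cat, CH2Cl2), then n-BuLi and paraformaldehyde, would add methyl and the hydroxymethyl carbon cis to each other and give the (E)-allylic alcohol 25 directly, which bypasses 24.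

Further compounds
F1 | step 9 | trimethylsilyl enol ether of 14 toward C6 (C6=C8, 8-trimethylsilyloxy) | CC1(OCCO1)CC[C@@H]2C(O[Si](C)(C)C)=C[C@@H]3C(C)(C)CCC[C@@]23C
F2 | step 9 | siloxycyclopropane from F1 (new CH2 bridging C6 and C8, 8-trimethylsilyloxy, cyclopropane face not specified) | CC1(OCCO1)CC[C@@H]2C4(O[Si](C)(C)C)CC4[C@@H]3C(C)(C)CCC[C@@]23C
F3 | step 9 | (5R,9S,10S)-6-chloro-13,13-ethylenedioxy-14,15,17-trinorlabdan-8-one (C6 not controlled) | CC1(OCCO1)CC[C@@H]2C(=O)CC(Cl)[C@@H]3C(C)(C)CCC[C@@]23C
F4 | step 9 | (5R,9S,10R)-13,13-ethylenedioxy-14,15,17-trinorlabd-6-en-8-one | CC1(OCCO1)CC[C@@H]2C(=O)C=C[C@@H]3C(C)(C)CCC[C@@]23C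
F5 | step 8 | (1S,7aS)-4,4,7a-trimethyl-1-[2-(2-methyl-1,3-dioxolan-2-yl)ethyl]-1,4,5,6,7,7a-hexahydro-2H-inden-2-one (C5=C6 enone, chain cis to the 7a-methyl) | CC1(OCCO1)CC[C@@H]2C(=O)C=C3C(C)(C)CCC[C@@]23C
F6 | step 15 | diethyl (5R,9S,10R)-17-(tert-butyldiphenylsilyloxy)-14,15-dinorlabda-7,13(16)-dien-13-yl phosphate | C=C(OP(=O)(OCC)OCC)CC[C@@H]1C(CO[Si](c2ccccc2)(c3ccccc3)C(C)(C)C)=CC[C@@H]4C(C)(C)CCC[C@@]14C
F7 | step 15 | (5R,9S,10R)-17-(tert-butyldiphenylsilyloxy)-15,16-dinorlabd-7-en-13-yne | C#CCC[C@@H]1C(CO[Si](c2ccccc2)(c3ccccc3)C(C)(C)C)=CC[C@@H]4C(C)(C)CCC[C@@]14C
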